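**Plan**

1. Retrosynthesis: ring B (C1–C10) is cut at C3–C4, an intramolecular allylation of a C3 aldehyde by the C4–C5(=C16) allyl unit. The lactone and the C6–Cl/C7–O pair are cut at C8–C17 (propionate aldol) and across a C6=C7 alkene (epoxide, then chloride). Further cuts are C6=C7 (aldol condensation), C8–C9 (acyl-anion addition) and, last, ring A at C10–C11.
2. Enabling feature: in ring A, C9–C10–C11–C12=C13 is a γ,δ-unsaturated acid, a Claisen retron (C9 at carboxyl level, C12=C13 the precursor of the 12-oxo-13-ene). Because C10 and C13 are also joined through C1–C14, the ester oxygen can be tied to C13. This gives a temporary δ-lactone (C9, O, C13, C14, C1, C10) that is not in the target and contracts to ring A when C10–C11 forms and O–C13 breaks.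
3. Forward order: δ-lactone (boron aldol, ylide lactone annulation, cuprate for quaternary C1), ring A by Ireland–Claisen ring contraction, iodolactonisation/elimination (C12–O, C13=C14), chain C8 to C4, propionate aldol/epoxidation/chloride opening/lactonisation, ring B by allylation, C12 oxidation, acetylation.
4. Stereochemistry: C2 comes from (S)-glycerate. C13 (reagent-controlled aldol) is a relay centre: it sets C1 (anti cuprate addition) and, through the boat [3,3] transition state, C10 and C11 before it becomes sp2. C12 (temporary) is set by iodolactonisation, C9 and C8 by Felkin–Anh additions, C17 by enolate geometry, C6/C7 by Shi epoxidation and invertive chloride opening, and C3 by Felkin–Anh allylation.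

Key step: step 5

Numbering remark: briarane numbering is used for all intermediates (ring A = C1, C10–C14; ring B = C1–C10; lactone = C7, C8, C17, C19; methyls C15 on C1, C18 on C17, C20 on C11; C16 = exocyclic methylene carbon).
Assumption: the (+)-Ipc2BCl aldol of step 2 is taken to follow the si-face preference known for methyl ketone enolates, and the (S)-acetonide is assumed not to override it.

**Route**

Step 1
Reactants: 1 methyl (4S)-2,2-dimethyl-1,3-dioxolane-4-carboxylate
Product: 3 methyl ketone 1-[(4S)-2,2-dimethyl-1,3-dioxolan-4-yl]ethan-1-one, via Weinreb amide 2 (not isolated)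
Conditions: MeNH(OMe)·HCl, i-PrMgCl, THF, −20 °C; then MeMgBr, 0 °C; aq. NH4Cl
Reagents that add atoms: methylmagnesium bromide, C[Mg]Br
Why: One-pot Weinreb ketone synthesis, in which the chelated tetrahedral intermediate survives until work-up so that addition stops at the ketone and the α-alkoxy centre (future C2) is not epimerised.

Step 2
Reactants: 3 methyl ketone; 4 (E)-but-2-enal
Product: 5 β-hydroxy ketone (3S,4E)-1-[(4S)-2,2-dimethyl-1,3-dioxolan-4-yl]-3-hydroxyhex-4-en-1-one
Conditions: (+)-Ipc2BCl, Et3N, Et2O, 0 °C; 4, −78 to −20 °C; H2O2, MeOH, pH 7 buffer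
Reagents that add atoms: none
Why: Reagent-controlled boron aldol reaction of the methyl-side diisopinocampheylboron enolate through a closed transition state should add 1,2 to the enal on its si face and set the C13 carbinol as (S).

Step 3
Reactants: 5 β-hydroxy ketone; 6 (triphenylphosphoranylidene)ketene
Product: 8 unsaturated δ-lactone, via ester ylide 7 (not isolated)
Conditions: PhMe, 110 °C
Reagents that add atoms: none
Why: The C13 hydroxyl adds to the ketene ylide and the resulting stabilised ester ylide closes onto the C1 ketone by intramolecular Wittig olefination (Bestmann lactone annulation) under neutral conditions, so β-elimination and epimerisation at C2 should be avoided and no new stereocentre arises.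

Step 4
Reactants: 8 unsaturated δ-lactone
Product: 9 δ-lactone with quaternary C1
Conditions: Me2CuLi, BF3·OEt2, Et2O, −78 to −40 °C; aq. NH4Cl
Reagents that add atoms: lithium dimethylcuprate, [Li+].C[Cu-]C
Why: Lewis-acid-assisted cuprate conjugate addition to the β,β-disubstituted 5,6-dihydropyran-2-one should occur axially and anti to the pseudo-equatorial C13 propenyl group, so Me-15 ends trans and the C2 side chain cis to propenyl, setting quaternary C1 by 1,3-induction from C13.

Step 5
Reactants: 9 δ-lactone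
Product: 12 ring A acid, via silyl ketene acetal 10 (not isolated), via silyl ester 11 (not isolated)
Conditions: LiN(i-Pr)2, t-BuMe2SiCl, DMPU, THF, −78 to 23 °C; PhMe, 100 °C; then cat. K2CO3, MeOH/H2O, 23 °C
Reagents that add atoms: none
Why: Deprotonation at C10 (the only enolisable position) and O-silylation give the cyclic silyl ketene acetal 10, an allyl vinyl ether C10=C9–O–C13–C12=C11 that should undergo a concerted suprafacial [3,3]-sigmatropic (Ireland–Claisen) shift on heating, breaking the O–C13 bond of the temporary lactone while C10–C11 forms. The closest known reaction type is the ring-contracting Ireland–Claisen rearrangement of silyl ketene acetals of ω-alkenyl lactones (and of 6-alkenyl-1,4-dioxan-2-ones) to cycloalkene carboxylic acids. Ring A (C1, C10, C11, C12, C13, C14) closes in a six-centre pericyclic mode in which the two-atom tether C1–C14 links termini C10 and C13, so only a boat-like, bicyclo[2.2.2]octane-shaped transition state is possible and the six-membered lactone is exchanged for the six-membered carbocycle. C10 is set because the new bond must form on the lactone face that carries the propenyl group (fixed by C13), which is cis to C2 and trans to Me-15, so the C9 carboxyl ends cis to Me-15 and trans to C2; C11 is set by the (E) geometry of the propenyl group, which in the enforced boat places Me-20 on the side of the C9–O bridge, that is cis to C9. The selectivity needed is clean chirality transfer from C13 (which becomes sp2 in C12=C13) without a competing chair pathway or E/Z leakage, and it is secured by the ring constraint of the lactone, the fixed endocyclic enolate geometry and the geometrically pure (E)-alkene. The product carries the C12=C13 alkene exactly where the C12 oxygen and the C13=C14 unsaturation are introduced next.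

Step 6
Reactants: 12 ring A acid
Product: 13 iodolactone
Conditions: I2, NaHCO3, MeCN/H2O, 0 °C, dark
Reagents that add atoms: iodine, II
Why: Iodolactonisation in which the axial C9 carboxylate opens the iodonium ion of C12=C13 in a trans-diaxial sense, placing the lactone oxygen on C12 cis to C9 (temporary C12 stereocentre) and iodine on C13 in a 6-oxabicyclo[3.2.1]octan-7-one.

Step 7
Reactants: 13 iodolactone
Product: 14 bridged unsaturated lactone
Conditions: DBU, PhMe, 80 °C
Reagents that add atoms: none
Why: E2 dehydroiodination removes the axial C14 hydrogen anti to the axial iodide (loss of the C12 hydrogen is geometrically excluded) and installs the C13=C14 alkene of ring A.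

Step 8
Reactants: 14 bridged unsaturated lactone
Product: 15 ring A 1-ethoxyvinyl ketone with free C12 hydroxyl
Conditions: CH2=C(OEt)Li (from ethyl vinyl ether, t-BuLi), THF, −78 °C; aq. NH4Cl
Reagents that add atoms: 1-ethoxyvinyllithium, [Li]C(=C)OCC
Why: Addition of an acyl-anion equivalent (α-alkoxyvinyllithium) to the strained lactone should stop at the ketone because the bridged lithium hemiketal persists at low temperature, which introduces C8 and C7 while enolisation toward the bridgehead C10 is disfavoured.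

Step 9
Reactants: 15 ring A 1-ethoxyvinyl ketone
Product: 17 α-hydroxy methyl ketone diol, via enol ether diol 16 (not isolated)
Conditions: NaBH4, CeCl3·7H2O, MeOH, −78 °C; then 0.1 M aq. HCl, THF, 0 °C
Reagents that add atoms: water, O
Why: Luche 1,2-reduction of the C9 ketone under Felkin–Anh control (hydride anti to quaternary C1, carbonyl oxygen turned toward C11 and the C12 hydroxyl) should set C9 as in the target, and mild hydrolysis of the enol ether then reveals the C8 methyl ketone.

Step 10
Reactants: 17 α-hydroxy methyl ketone diol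
Product: 18 bis(tert-butyldimethylsilyl) ether
Conditions: t-BuMe2SiOTf, 2,6-lutidine, CH2Cl2, −78 to 0 °C
Reagents that add atoms: tert-butyldimethylsilyl trifluoromethanesulfonate, CC(C)(C)[Si](C)(C)OS(=O)(=O)C(F)(F)F
Why: O-silylation of both secondary alcohols gives bulky non-chelating ethers at C9 and C12 that tolerate the enolate chemistry and later enforce Felkin–Anh addition at C8.

Step 11
Reactants: 19 2-methylidenepropane-1,3-diol
Product: 20 mono(tert-butyldimethylsilyl) ether
Conditions: NaH (1 equiv), t-BuMe2SiCl, THF, 0 to 23 °C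
Reagents that add atoms: tert-butyldimethylsilyl chloride, CC(C)(C)[Si](C)(C)Cl
Why: Monosilylation of the symmetric diol through its sparingly soluble monosodium alkoxide is a standard desymmetrising protection.

Step 12
Reactants: 20 mono(tert-butyldimethylsilyl) ether
Product: 21 2-(silyloxymethyl)acrolein
Conditions: MnO2, CH2Cl2, 23 °C
Reagents that add atoms: none
Why: MnO2 oxidises the allylic alcohol selectively to the 2-substituted enal without over-oxidation.

Step 13
Reactants: 18 bis(tert-butyldimethylsilyl) ether; 21 2-(silyloxymethyl)acrolein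
Product: 24 (6E)-dienone, via aldol adduct 22 (not isolated), via mesylate 23 (not isolated)
Conditions: LiN(i-Pr)2, THF, −78 °C; 21; then MsCl, Et3N, −78 to 23 °C
Reagents that add atoms: none
Why: Kinetic deprotonation at the C7 methyl (not at the hindered C9–H), 1,2-aldol addition to the enal and in-flask mesylation with E1cB elimination (aldol condensation) should give the (E)-C6=C7 dienone, the C6 carbinol centre of the intermediates being destroyed.

Step 14
Reactants: 24 (6E)-dienone; 25 methyl propanoate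
Product: 26 tertiary alcohol methyl ester
Conditions: 25, LiN(i-Pr)2, THF/DMPU, −78 °C; then 24, −78 °C; AcOH quench at −78 °C
Reagents that add atoms: none
Why: Aldol addition of the lithium enolate of methyl propanoate (C18 methyl cis to OLi, as formed in THF/DMPU) to the C8 ketone through a Zimmerman–Traxler transition state should occur anti to the C9 silyloxy group (polar Felkin–Anh) to set C8, and with the branched C9 substituent equatorial it sets C17.

Step 15
Reactants: 26 tertiary alcohol methyl ester
Product: 27 (6R,7S)-vinyl epoxide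
Conditions: D-fructose-derived Shi ketone (30 mol %), KHSO5, K2CO3, Bu4NHSO4, MeCN/CH2(OMe)2/aq. buffer (pH 10.5), 0 °C
Reagents that add atoms: potassium peroxymonosulfate, [K+].[O-]S(=O)(=O)OO
Why: Shi asymmetric epoxidation is selective for the trans-disubstituted C6=C7 alkene over the 1,1-disubstituted C5=C16 and the cis ring A alkene, and the spiro transition state of the D-fructose-derived dioxirane should deliver the (6R,7S) epoxide by reagent control.

Step 16
Reactants: 27 (6R,7S)-vinyl epoxide
Product: 29 chloro lactone, via chlorohydrin ester 28 (not isolated)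
Conditions: TiCl(O-i-Pr)3, CH2Cl2, 0 °C; then PPTS (cat.), PhH, 40 °C
Reagents that add atoms: chlorotitanium triisopropoxide, CC(C)O[Ti](Cl)(OC(C)C)OC(C)C
Why: Titanium-assisted regioselective opening of the 2,3-epoxy alcohol delivers chloride with inversion to the distal allylic C6 (C7 being neopentyl-like), which sets the C6–Cl/C7–O anti pair, and the freed C7 hydroxyl then lactonises onto the methyl ester (5-exo-trig acyl substitution) to give the γ-lactone with the free C8 hydroxyl.

Step 17
Reactants: 29 chloro lactone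
Product: 30 C4 primary allylic alcohol
Conditions: HF·pyridine, pyridine, THF, 0 °C
Reagents that add atoms: none
Why: Fluoride-mediated desilylation removes the unhindered primary allylic silyl ether much faster than the two hindered secondary ones.

Step 18
Reactants: 30 C4 primary allylic alcohol
Product: 31 C4 allylic bromide
Conditions: CBr4, PPh3, CH2Cl2, 0 °C
Reagents that add atoms: carbon tetrabromide, BrC(Br)(Br)Br
Why: Appel bromination converts the primary allylic alcohol under neutral conditions, direct and allylic substitution giving the same product on the symmetric 2-methylene allyl unit and the tertiary C8 hydroxyl being inert.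

Step 19
Reactants: 31 C4 allylic bromide
Product: 32 C2,C3-diol
Conditions: Zn(NO3)2·6H2O, MeCN, 50 °C
Reagents that add atoms: none
Why: Mild Lewis-acid hydrolysis of the terminal acetonide should leave the secondary silyl ethers, the lactone and both allylic halides untouched.

Step 20
Reactants: 32 C2,C3-diol
Product: 33 C2,C3-bis(triethylsilyl) ether
Conditions: Et3SiOTf, 2,6-lutidine, CH2Cl2, −78 °C
Reagents that add atoms: triethylsilyl trifluoromethanesulfonate, CC[Si](CC)(CC)OS(=O)(=O)C(F)(F)F
Why: O-silylation with a non-nucleophilic base protects the primary and secondary hydroxyls while the hindered tertiary C8 hydroxyl and the allylic bromide are spared.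

Step 21
Reactants: 33 C2,C3-bis(triethylsilyl) ether
Product: 34 C3 aldehyde
Conditions: (COCl)2, DMSO, CH2Cl2, −78 to −30 °C; i-Pr2NEt
Reagents that add atoms: none
Why: Swern oxidation cleaves and oxidises a primary triethylsilyl ether directly to the aldehyde while secondary silyl ethers stay, giving the α-silyloxy aldehyde without a free α-hydroxy aldehyde.

Step 22
Reactants: 34 C3 aldehyde
Product: 35 ring B alcohol
Conditions: CrCl2, THF, high dilution, slow addition, 23 °C
Reagents that add atoms: none
Why: Intramolecular Nozaki–Hiyama allylation, in which divalent chromium inserts into the primary allylic C–Br bond far faster than into the secondary C6–Cl bond and the allylchromium adds to the C3 aldehyde through a six-membered transition state anti to the C2 silyloxy group (Felkin–Anh), should close the ten-membered ring B and set C3, either terminus of the symmetric allyl unit giving the same 5(16)-methylene product.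

Step 23
Reactants: 35 ring B alcohol
Product: 36 pentaol
Conditions: HF·pyridine, THF, 0 to 23 °C
Reagents that add atoms: none
Why: Global fluoride desilylation frees the C2, C9 and C12 hydroxyls without touching the lactone or the allylic chloride.

Step 24
Reactants: 36 pentaol
Product: 37 12-oxo tetraol
Conditions: MnO2, CH2Cl2, 23 °C
Reagents that add atoms: none
Why: MnO2 oxidises only the allylic C12 alcohol to the ring A enone, since the C2, C3, C9 and C8 hydroxyls are not allylic.

Step 25
Reactants: 37 12-oxo tetraol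
Product: 38 target CNP0391614.1
Conditions: Ac2O, pyridine, cat. DMAP, CH2Cl2, 0 to 23 °C
Reagents that add atoms: acetic anhydride, CC(=O)OC(C)=O
Why: Acetylation esterifies the three secondary hydroxyls at C2, C3 and C9 while the hindered tertiary C8 hydroxyl is not acylated under these mild conditions.

**Compound list**

1 | methyl (4S)-2,2-dimethyl-1,3-dioxolane-4-carboxylate | COC(=O)[C@@H]1COC(C)(C)O1 | starting material
2 | (4S)-N-methoxy-N,2,2-trimethyl-1,3-dioxolane-4-carboxamide (Weinreb amide) | CON(C)C(=O)[C@@H]1COC(C)(C)O1 | intermediate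
3 | 1-[(4S)-2,2-dimethyl-1,3-dioxolan-4-yl]ethan-1-one | CC(=O)[C@@H]1COC(C)(C)O1 | intermediate
4 | (E)-but-2-enal | C/C=C/C=O | starting material
5 | (3S,4E)-1-[(4S)-2,2-dimethyl-1,3-dioxolan-4-yl]-3-hydroxyhex-4-en-1-one | C/C=C/[C@@H](O)CC(=O)[C@@H]1COC(C)(C)O1 | intermediate
6 | (triphenylphosphoranylidene)ketene | O=C=C=P(c1ccccc1)(c1ccccc1)c1ccccc1 | starting material
7 | ester ylide: (triphenylphosphoranylidene)acetate of the C13 hydroxyl of 5 | C/C=C/[C@H](CC(=O)[C@@H]1COC(C)(C)O1)OC(=O)C=P(c1ccccc1)(c1ccccc1)c1ccccc1 | intermediate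
8 | (6S)-4-[(4R)-2,2-dimethyl-1,3-dioxolan-4-yl]-6-[(E)-prop-1-enyl]-5,6-dihydro-2H-pyran-2-one | O=C1C=C([C@@H]2COC(C)(C)O2)C[C@@H](/C=C/C)O1 | intermediate
9 | (4S,6S)-4-[(4R)-2,2-dimethyl-1,3-dioxolan-4-yl]-4-methyl-6-[(E)-prop-1-enyl]oxan-2-one (methyl trans, dioxolanyl cis to propenyl) | O=C1C[C@@](C)([C@@H]2COC(C)(C)O2)C[C@@H](/C=C/C)O1 | intermediate
10 | tert-butyldimethylsilyl ketene acetal of 9 (C10=C9 enol silyl ether in the lactone ring) | CC(C)(C)[Si](C)(C)OC1=C[C@@](C)([C@@H]2COC(C)(C)O2)C[C@@H](/C=C/C)O1 | intermediate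
11 | tert-butyldimethylsilyl ester of acid 12 | CC(C)(C)[Si](C)(C)OC(=O)[C@H]1[C@@H](C)C=CC[C@]1(C)[C@@H]2COC(C)(C)O2 | intermediate
12 | (1S,2S,6S)-6-[(4R)-2,2-dimethyl-1,3-dioxolan-4-yl]-2,6-dimethylcyclohex-3-ene-1-carboxylic acid (ring A; C9 carboxyl cis to Me-15 and Me-20) | O=C(O)[C@H]1[C@@H](C)C=CC[C@]1(C)[C@@H]2COC(C)(C)O2 | intermediate
13 | iodolactone: C9 carbonyl bridged through oxygen to C12 (6-oxabicyclo[3.2.1]octan-7-one), iodine on C13 trans to the lactone oxygen | O=C1O[C@H]2[C@H](I)C[C@](C)([C@@H]3COC(C)(C)O3)[C@@H]1[C@H]2C | intermediate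
14 | bridged unsaturated lactone (6-oxabicyclo[3.2.1]oct-3-en-7-one with C13=C14) | O=C1O[C@H]2C=C[C@](C)([C@@H]3COC(C)(C)O3)[C@@H]1[C@H]2C | intermediate
15 | ring A 1-ethoxyvinyl ketone (C9 ketone, C8 enol ether carbon, free C12 hydroxyl cis to C9) | C=C(OCC)C(=O)[C@H]1[C@@H](C)[C@@H](O)C=C[C@]1(C)[C@@H]2COC(C)(C)O2 | intermediate
16 | enol ether diol (C9 carbinol as in the target, C12 hydroxyl) | C=C(OCC)[C@@H](O)[C@H]1[C@@H](C)[C@@H](O)C=C[C@]1(C)[C@@H]2COC(C)(C)O2 | intermediate
17 | α-hydroxy methyl ketone diol (C9 OH, C8 ketone, C7 methyl, C12 OH) | CC(=O)[C@@H](O)[C@H]1[C@@H](C)[C@@H](O)C=C[C@]1(C)[C@@H]2COC(C)(C)O2 | intermediate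
18 | C9,C12-bis(tert-butyldimethylsilyl) ether of 17 | CC(=O)[C@@H](O[Si](C)(C)C(C)(C)C)[C@H]1[C@@H](C)[C@@H](O[Si](C)(C)C(C)(C)C)C=C[C@]1(C)[C@@H]2COC(C)(C)O2 | intermediate
19 | 2-methylidenepropane-1,3-diol | C=C(CO)CO | starting material
20 | 2-{[(tert-butyldimethylsilyl)oxy]methyl}prop-2-en-1-ol | C=C(CO)CO[Si](C)(C)C(C)(C)C | intermediate
21 | 2-{[(tert-butyldimethylsilyl)oxy]methyl}prop-2-enal | C=C(C=O)CO[Si](C)(C)C(C)(C)C | intermediate
22 | aldol adduct (C6 carbinol, both C6 epimers) | C=C(CO[Si](C)(C)C(C)(C)C)C(O)CC(=O)[C@@H](O[Si](C)(C)C(C)(C)C)[C@H]1[C@@H](C)[C@@H](O[Si](C)(C)C(C)(C)C)C=C[C@]1(C)[C@@H]2COC(C)(C)O2 | intermediate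
23 | C6 mesylate of 22 (both C6 epimers) | C=C(CO[Si](C)(C)C(C)(C)C)C(OS(C)(=O)=O)CC(=O)[C@@H](O[Si](C)(C)C(C)(C)C)[C@H]1[C@@H](C)[C@@H](O[Si](C)(C)C(C)(C)C)C=C[C@]1(C)[C@@H]2COC(C)(C)O2 | intermediate
24 | (6E)-dienone (C8 ketone, C6=C7, C5=C16, C4 silyl ether) | C=C(CO[Si](C)(C)C(C)(C)C)/C=C/C(=O)[C@@H](O[Si](C)(C)C(C)(C)C)[C@H]1[C@@H](C)[C@@H](O[Si](C)(C)C(C)(C)C)C=C[C@]1(C)[C@@H]2COC(C)(C)O2 | intermediate
25 | methyl propanoate | CCC(=O)OC | starting material
26 | (8R,9S,17R) tertiary alcohol methyl ester (C8 OH, C17 methyl, C19 ester) | C=C(CO[Si](C)(C)C(C)(C)C)/C=C/[C@@](O)([C@@H](C)C(=O)OC)[C@@H](O[Si](C)(C)C(C)(C)C)[C@H]1[C@@H](C)[C@@H](O[Si](C)(C)C(C)(C)C)C=C[C@]1(C)[C@@H]2COC(C)(C)O2 | intermediate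
27 | (6R,7S)-trans-epoxide of 26 | C=C(CO[Si](C)(C)C(C)(C)C)[C@H]1O[C@@H]1[C@@](O)([C@@H](C)C(=O)OC)[C@@H](O[Si](C)(C)C(C)(C)C)[C@H]2[C@@H](C)[C@@H](O[Si](C)(C)C(C)(C)C)C=C[C@]2(C)[C@@H]3COC(C)(C)O3 | intermediate
28 | (6S,7R) chlorohydrin methyl ester (C6 Cl, C7 OH, C8 OH) | C=C(CO[Si](C)(C)C(C)(C)C)[C@H](Cl)[C@H](O)[C@@](O)([C@@H](C)C(=O)OC)[C@@H](O[Si](C)(C)C(C)(C)C)[C@H]1[C@@H](C)[C@@H](O[Si](C)(C)C(C)(C)C)C=C[C@]1(C)[C@@H]2COC(C)(C)O2 | intermediate
29 | chloro lactone (γ-lactone C7–O–C19, free C8 OH, C6 Cl, C4 silyl ether) | C=C(CO[Si](C)(C)C(C)(C)C)[C@H](Cl)[C@@H]1OC(=O)[C@H](C)[C@@]1(O)[C@@H](O[Si](C)(C)C(C)(C)C)[C@H]2[C@@H](C)[C@@H](O[Si](C)(C)C(C)(C)C)C=C[C@]2(C)[C@@H]3COC(C)(C)O3 | intermediate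
30 | C4 primary allylic alcohol of 29 | C=C(CO)[C@H](Cl)[C@@H]1OC(=O)[C@H](C)[C@@]1(O)[C@@H](O[Si](C)(C)C(C)(C)C)[C@H]2[C@@H](C)[C@@H](O[Si](C)(C)C(C)(C)C)C=C[C@]2(C)[C@@H]3COC(C)(C)O3 | intermediate
31 | C4 allylic bromide | C=C(CBr)[C@H](Cl)[C@@H]1OC(=O)[C@H](C)[C@@]1(O)[C@@H](O[Si](C)(C)C(C)(C)C)[C@H]2[C@@H](C)[C@@H](O[Si](C)(C)C(C)(C)C)C=C[C@]2(C)[C@@H]3COC(C)(C)O3 | intermediate
32 | C2,C3-diol (acetonide removed) | C=C(CBr)[C@H](Cl)[C@@H]1OC(=O)[C@H](C)[C@@]1(O)[C@@H](O[Si](C)(C)C(C)(C)C)[C@H]2[C@@H](C)[C@@H](O[Si](C)(C)C(C)(C)C)C=C[C@]2(C)[C@@H](O)CO | intermediate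
33 | C2,C3-bis(triethylsilyl) ether | C=C(CBr)[C@H](Cl)[C@@H]1OC(=O)[C@H](C)[C@@]1(O)[C@@H](O[Si](C)(C)C(C)(C)C)[C@H]2[C@@H](C)[C@@H](O[Si](C)(C)C(C)(C)C)C=C[C@]2(C)[C@@H](O[Si](CC)(CC)CC)CO[Si](CC)(CC)CC | intermediate
34 | C3 aldehyde with C2 triethylsilyl ether and C4 bromide | C=C(CBr)[C@H](Cl)[C@@H]1OC(=O)[C@H](C)[C@@]1(O)[C@@H](O[Si](C)(C)C(C)(C)C)[C@H]2[C@@H](C)[C@@H](O[Si](C)(C)C(C)(C)C)C=C[C@]2(C)[C@@H](O[Si](CC)(CC)CC)C=O | intermediate
35 | ring B alcohol (briarane skeleton; C3 OH, C2 triethylsilyl ether, C9 and C12 tert-butyldimethylsilyl ethers) | C=C1C[C@H](O)[C@H](O[Si](CC)(CC)CC)[C@@]2(C)C=C[C@H](O[Si](C)(C)C(C)(C)C)[C@H](C)[C@@H]2[C@H](O[Si](C)(C)C(C)(C)C)[C@]2(O)[C@@H](C)C(=O)O[C@H]2[C@H]1Cl | intermediate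
36 | pentaol (C2, C3, C8, C9, C12 hydroxyls) | C=C1C[C@H](O)[C@H](O)[C@@]2(C)C=C[C@H](O)[C@H](C)[C@@H]2[C@H](O)[C@]2(O)[C@@H](C)C(=O)O[C@H]2[C@H]1Cl | intermediate
37 | 12-oxo tetraol (ring A enone) | C=C1C[C@H](O)[C@H](O)[C@@]2(C)C=CC(=O)[C@H](C)[C@@H]2[C@H](O)[C@]2(O)[C@@H](C)C(=O)O[C@H]2[C@H]1Cl | intermediate
38 | CNP0391614.1 (1S,2R,3S,6S,7R,8R,9S,10S,11R,17R) | C=C1C[C@H](OC(C)=O)[C@H](OC(C)=O)[C@@]2(C)C=CC(=O)[C@H](C)[C@@H]2[C@H](OC(C)=O)[C@]2(O)[C@@H](C)C(=O)O[C@H]2[C@H]1Cl | target

**Step count and risks**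

Total step count: 25. Longest linear sequence: 23 steps (steps 1–10 and 13–25; steps 11–12 make the enal 21).

Steps most likely to fail:

Step 14. The propionate enolate may add in a conjugate sense (at C16 or C6) instead of at the hindered C8 carbonyl, the tertiary aldolate may revert by retro-aldol, and the Felkin–Anh preference may be eroded. The fallback replaces the intermolecular aldol by an intramolecular Reformatsky closure. It sets out from dienone 24: nucleophilic epoxidation of the enone bond (t-BuOOH, La(O-i-Pr)3, (R)-BINOL, Ph3As=O) should give epoxy ketone F1; opening at the allylic C6 with TiCl(O-i-Pr)3 should give chlorohydrin ketone F2; acylation of the C7 hydroxyl with 2-bromopropanoyl bromide and pyridine should give bromo ester F3; and activated zinc (Zn, Me3SiCl, THF) should form the zinc enolate, which closes onto the C8 ketone with the bulky C6, C9 and C18 groups mutually trans. The fallback returns to the route at chloro lactone 29.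

Step 16. Chloride may attack C16 with allylic transposition, or the ester carbonyl may open the epoxide at C7, so that chlorine and the lactone oxygen end at the wrong positions. The fallback replaces epoxide opening by halolactonisation and sets out from ester 26: saponification (LiOH, THF/H2O) should give carboxylic acid F4, and catalytic asymmetric chlorolactonisation (1,3-dichloro-5,5-dimethylhydantoin, (DHQD)2PHAL or its pseudo-enantiomer, chosen for the 6S,7R sense) should add chlorine to C6 and the carboxylate to C7 anti across the (E)-alkene in a 5-exo mode. It returns to the route at chloro lactone 29.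

Step 22. Oligomerisation may outrun ring closure, chromium may insert into the C6–Cl bond, the C3 alkoxide may displace the C6 chloride across the ring, and facial selectivity at C3 may be poor. The fallback closes the same ring by a carbonyl–ene reaction instead of an organochromium addition and sets out from bromide 31: radical reduction (Bu3SnH, AIBN, PhH, 80 °C) should give isopropenyl lactone F5; the conditions of steps 19–21 should then give diol F6, bis(triethylsilyl) ether F7 and aldehyde F8; and Me2AlCl (CH2Cl2, −78 °C, high dilution) should promote a type 2 intramolecular carbonyl–ene reaction in which the methylene terminus bonds to C3 and a methyl hydrogen is transferred, giving the 5(16)-methylene homoallylic alcohol. It returns to the route at ring B alcohol 35.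

Further compounds
F1 | step 14 | (6R,7S)-epoxy ketone from dienone 24 | C=C(CO[Si](C)(C)C(C)(C)C)[C@H]1O[C@@H]1C(=O)[C@@H](O[Si](C)(C)C(C)(C)C)[C@H]2[C@@H](C)[C@@H](O[Si](C)(C)C(C)(C)C)C=C[C@]2(C)[C@@H]3COC(C)(C)O3
F2 | step 14 | (6S,7R)-6-chloro-7-hydroxy C8 ketone | C=C(CO[Si](C)(C)C(C)(C)C)[C@H](Cl)[C@H](O)C(=O)[C@@H](O[Si](C)(C)C(C)(C)C)[C@H]1[C@@H](C)[C@@H](O[Si](C)(C)C(C)(C)C)C=C[C@]1(C)[C@@H]2COC(C)(C)O2
F3 | step 14 | C7 2-bromopropanoate of F2 (both epimers at the bromine-bearing carbon) | C=C(CO[Si](C)(C)C(C)(C)C)[C@H](Cl)[C@H](OC(=O)C(C)Br)C(=O)[C@@H](O[Si](C)(C)C(C)(C)C)[C@H]1[C@@H](C)[C@@H](O[Si](C)(C)C(C)(C)C)C=C[C@]1(C)[C@@H]2COC(C)(C)O2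
F4 | step 16 | carboxylic acid from ester 26 | C=C(CO[Si](C)(C)C(C)(C)C)/C=C/[C@@](O)([C@@H](C)C(=O)O)[C@@H](O[Si](C)(C)C(C)(C)C)[C@H]1[C@@H](C)[C@@H](O[Si](C)(C)C(C)(C)C)C=C[C@]1(C)[C@@H]2COC(C)(C)O2
F5 | step 22 | isopropenyl lactone (C4 methyl in place of CH2Br of 31) | C=C(C)[C@H](Cl)[C@@H]1OC(=O)[C@H](C)[C@@]1(O)[C@@H](O[Si](C)(C)C(C)(C)C)[C@H]2[C@@H](C)[C@@H](O[Si](C)(C)C(C)(C)C)C=C[C@]2(C)[C@@H]3COC(C)(C)O3
F6 | step 22 | C2,C3-diol of F5 | C=C(C)[C@H](Cl)[C@@H]1OC(=O)[C@H](C)[C@@]1(O)[C@@H](O[Si](C)(C)C(C)(C)C)[C@H]2[C@@H](C)[C@@H](O[Si](C)(C)C(C)(C)C)C=C[C@]2(C)[C@@H](O)CO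
F7 | step 22 | C2,C3-bis(triethylsilyl) ether of F6 | C=C(C)[C@H](Cl)[C@@H]1OC(=O)[C@H](C)[C@@]1(O)[C@@H](O[Si](C)(C)C(C)(C)C)[C@H]2[C@@H](C)[C@@H](O[Si](C)(C)C(C)(C)C)C=C[C@]2(C)[C@@H](O[Si](CC)(CC)CC)CO[Si](CC)(CC)CC
F8 | step 22 | C3 aldehyde with isopropenyl group | C=C(C)[C@H](Cl)[C@@H]1OC(=O)[C@H](C)[C@@]1(O)[C@@H](O[Si](C)(C)C(C)(C)C)[C@H]2[C@@H](C)[C@@H](O[Si](C)(C)C(C)(C)C)C=C[C@]2(C)[C@@H](O[Si](CC)(CC)CC)C=O
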